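**Retrosynthetic overview**
1. Feature (rings lettered A to F from the 2,4,6-trihydroxyphenoxy end): rings D, E and F are three syringyl units joined head to tail. The oxygen on C4 of D is bonded to C1 of E and the oxygen on C4 of E to C1 of F. Each of these oxygens, and the C4-OH of F, lies between oxygenated C3 and C5.
2. Endgame: fifteen-fold O-demethylation, preceded by an Ullmann union at the C2(ring C)-O bond of DEF phenol 11 (OH on C1 of D) with ABC iodide 21.
3. DEF: the C1-OH of D comes from a methyl ester (reduction, oxidation, Baeyer-Villiger). Ester trimer 6 is cut at O-C1(E) and O-C1(F) into methyl syringate 1 and two molecules of syringic acid 2 (oxidative decarboxylative phenoxyl coupling).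
4. ABC: O-C1(B) and O-C1(C) are made by two Ullmann couplings. The halogen on C2 of ring C is installed in the monomer (18), because halogenation of a finished ABC triaryl ether would attack the phloroglucinol-type ring A instead.
5. No ring is built, since all six benzene rings are purchased. They are joined in the order D-E and E-F (one flask), A-B, B-C, then C-D.

Key step: step 1

Remark: the target has no stereocentre and no configurationally stable axis, so no SMILES carries a stereodescriptor. In ring C, C1 bears the oxygen to ring B, C2 the oxygen to ring D, C3 to C5 the three hydroxyl groups, and C6 is CH.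

Step 1
Reactants: 1 methyl syringate (1 equiv); 2 syringic acid (2 equiv)
Product: 6 DEF trimer phenol (methyl 4-[4-(4-hydroxy-3,5-dimethoxyphenoxy)-3,5-dimethoxyphenoxy]-3,5-dimethoxybenzoate), via first dienone acid 3 (not isolated), via DE dimer phenol 4 (not isolated), via second dienone acid 5 (not isolated)
Conditions: Ag2O (2.1 equiv, portionwise), slow addition of 2 (2.0 equiv, 8 h), CH2Cl2-acetone, 4 Å MS, Ar, dark, 0 °C to rt; aq. NaHCO3 wash; chromatography
Reagents that add atoms: none
Why: Proposed new method: monovalent silver removes one electron (with a proton) from each phenol, the oxygen of the phenoxyl radical of 1 combines with the spin-bearing, carboxyl-substituted C1 of the phenoxyl radical of 2 to give dienone acid 3 (a vinylogous beta-keto acid), which rearomatises irreversibly by loss of CO2 to 4, and the same sequence on 4 with a second molecule of 2 (via 5) gives 6, so that O-C1(E) and then O-C1(F) are formed. The closest known reaction types are the oxidase-catalysed decarboxylative polymerisation of syringic acid to poly(2,6-dimethoxy-1,4-phenylene oxide) and the C-O polymerisation of 2,6-disubstituted phenols by Ag2O or copper-amine oxidants, whereas interception at a discrete ester-capped trimer has not been shown. No ring is closed and no stereocentre is created. The O-to-para-carbon mode is favoured by the substrate, because both ortho carbons carry methoxy groups, combination at the ester-bearing C1 of 1 or at the aryloxy-bearing C1 of a chain end gives dienones that cannot expel a stable fragment and so revert, and para-para C-C union would join two fully substituted carbons and is second order in the radical of 2, which the slow feed keeps dilute. Direction and cross-selectivity follow from the ester, which cannot leave, so 1 reacts only through its oxygen and becomes ring D, the radicals of 1, 4 and 6 have no irreversible self-reaction and should build up as persistent radicals that capture the transient radical of 2, and chains started by 2 itself keep a free carboxyl group and go into the NaHCO3 wash. Chain length is the weak point, since it rests only on one equivalent of 1 per two of 2, the slow feed and the limiting charge of oxidant, while 4 and 6 are oxidised more easily than 1 and quinone-ketal redistribution can exchange terminal units, so 6 has to be separated from shorter and longer homologues.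

Step 2
Reactants: 6 DEF trimer phenol
Product: 7 DEF ester (methyl 4-[3,5-dimethoxy-4-(3,4,5-trimethoxyphenoxy)phenoxy]-3,5-dimethoxybenzoate)
Conditions: MeI, K2CO3, DMF, rt
Reagents that add atoms: iodomethane, IC
Why: Williamson ether synthesis, in which the C4-OH of ring F is the only acidic site of 6 and the methyl ester is inert to K2CO3 at room temperature.

Step 3
Reactants: 7 DEF ester
Product: 8 DEF benzylic alcohol ({4-[3,5-dimethoxy-4-(3,4,5-trimethoxyphenoxy)phenoxy]-3,5-dimethoxyphenyl}methanol)
Conditions: LiAlH4, THF, 0 °C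
Reagents that add atoms: none
Why: Hydride reduction of an aromatic ester to the benzylic alcohol, to which aryl methyl ethers and diaryl ethers are inert.

Step 4
Reactants: 8 DEF benzylic alcohol
Product: 9 DEF aldehyde (4-[3,5-dimethoxy-4-(3,4,5-trimethoxyphenoxy)phenoxy]-3,5-dimethoxybenzaldehyde)
Conditions: activated MnO2, CH2Cl2, rt
Reagents that add atoms: none
Why: Heterogeneous MnO2 oxidation is selective for benzylic alcohols and stops at the aldehyde.

Step 5
Reactants: 9 DEF aldehyde
Product: 11 DEF phenol (4-[3,5-dimethoxy-4-(3,4,5-trimethoxyphenoxy)phenoxy]-3,5-dimethoxyphenol), via DEF aryl formate 10 (not isolated)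
Conditions: mCPBA, CH2Cl2, 0 °C to rt; aq. NaHCO3 wash; then K2CO3 (cat.), MeOH, rt
Reagents that add atoms: mCPBA, OOC(=O)c1cccc(Cl)c1
Why: Baeyer-Villiger oxidation (the peracid counterpart of the Dakin reaction, needed because 9 has no free para-hydroxyl group), in which the electron-rich 4-aryloxy-3,5-dimethoxyphenyl group migrates in the Criegee adduct in preference to hydride, as with 3,4,5-trialkoxybenzaldehydes, and formate 10 is cleaved by base-catalysed methanolysis.

Step 6
Reactants: 12 4-bromo-2,6-dimethoxyphenol
Product: 13 2-(benzyloxy)-5-bromo-1,3-dimethoxybenzene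
Conditions: BnBr, K2CO3, DMF, rt
Reagents that add atoms: benzyl bromide, BrCc1ccccc1
Why: Williamson ether synthesis masks the future C4 oxygen of ring B, so that 13 can act only as the electrophile in the next coupling.

Step 7
Reactants: 13 2-(benzyloxy)-5-bromo-1,3-dimethoxybenzene; 14 2,4,6-trimethoxyphenol
Product: 15 AB benzyl ether (2-[4-(benzyloxy)-3,5-dimethoxyphenoxy]-1,3,5-trimethoxybenzene)
Conditions: CuI (10 mol %), picolinic acid (20 mol %), K3PO4, DMSO, 100 °C, Ar
Reagents that add atoms: none
Why: Ligand-accelerated Ullmann diaryl ether synthesis, in which picolinate-ligated monovalent copper accepts di-ortho-substituted phenoxides and the C-Br carbon of 13 has only hydrogen neighbours.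

Step 8
Reactants: 15 AB benzyl ether
Product: 16 AB phenol (2,6-dimethoxy-4-(2,4,6-trimethoxyphenoxy)phenol)
Conditions: H2 (1 atm), Pd/C, EtOAc-MeOH, rt
Reagents that add atoms: none
Why: Catalytic hydrogenolysis of the benzyl ether, with no halogen or other reducible group present in 15.

Step 9
Reactants: 17 5-iodo-1,2,3-trimethoxybenzene
Product: 18 2-bromo-1-iodo-3,4,5-trimethoxybenzene
Conditions: NBS, MeCN, 0 °C to rt, dark
Reagents that add atoms: N-bromosuccinimide, O=C1CCC(=O)N1Br
Why: Electrophilic aromatic bromination, in which the two free positions of 17 are equivalent and each lies ortho to one methoxy group and para to another, so a single monobromide should form before the more nucleophilic ring A is in the molecule.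

Step 10
Reactants: 16 AB phenol; 18 2-bromo-1-iodo-3,4,5-trimethoxybenzene
Product: 19 ABC bromide (2-bromo-1-[2,6-dimethoxy-4-(2,4,6-trimethoxyphenoxy)phenoxy]-3,4,5-trimethoxybenzene)
Conditions: CuI (10 mol %), picolinic acid (20 mol %), K3PO4, DMSO, 80 °C, Ar
Reagents that add atoms: none
Why: Chemoselective Ullmann diaryl ether synthesis, in which copper activates the C-I bond far faster than the C-Br bond, as with 1-bromo-2-iodoarenes in general, and the bromide left in 19 is shielded by two ortho oxygen substituents.

Step 11
Reactants: 19 ABC bromide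
Product: 21 ABC iodide (1-[2,6-dimethoxy-4-(2,4,6-trimethoxyphenoxy)phenoxy]-2-iodo-3,4,5-trimethoxybenzene), via ABC aryllithium 20 (not isolated)
Conditions: n-BuLi, THF, -78 °C; then I2, -78 °C to rt
Reagents that add atoms: iodine, [I][I]
Why: Bromine-lithium exchange followed by iodinolysis, where exchange at -78 °C is much faster than deprotonation of the methoxy-flanked ring positions and 20 is stabilised by its two ortho oxygen substituents.

Step 12
Reactants: 11 DEF phenol; 21 ABC iodide
Product: 22 pentadeca-O-methyl ether of the target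
Conditions: CuI (30 mol %), picolinic acid (60 mol %), K3PO4, DMSO, 110 °C, Ar
Reagents that add atoms: none
Why: Ullmann diaryl ether synthesis between an unhindered phenoxide and a di-ortho-oxygenated aryl iodide, a demanding but known substrate class for picolinate-ligated copper, with iodide in place of bromide and a raised copper loading to offset the crowding at C2 of ring C.

Step 13
Reactants: 22 pentadeca-O-methyl ether of the target
Product: 23 CNP0270681.0 (target)
Conditions: BBr3 (30 equiv), CH2Cl2, -78 °C to rt; degassed H2O, 0 °C; Sephadex LH-20 under Ar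
Reagents that add atoms: none
Why: Lewis-acid ether cleavage, in which BBr3 binds each methoxy oxygen and bromide removes the methyl group by SN2 attack, the diaryl ether oxygens offer no sp3 carbon and survive, and hydrolysis of the aryl borates frees the fifteen phenols.

**Compound list**
1 | methyl syringate (methyl 4-hydroxy-3,5-dimethoxybenzoate) | COC(=O)c1cc(OC)c(O)c(OC)c1 | starting material
2 | syringic acid (4-hydroxy-3,5-dimethoxybenzoic acid) | COc1cc(C(=O)O)cc(OC)c1O | starting material
3 | first dienone acid, 1-[2,6-dimethoxy-4-(methoxycarbonyl)phenoxy]-3,5-dimethoxy-4-oxocyclohexa-2,5-diene-1-carboxylic acid | COC(=O)c1cc(OC)c(OC2(C(=O)O)C=C(OC)C(=O)C(OC)=C2)c(OC)c1 | intermediate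
4 | DE dimer phenol, methyl 4-(4-hydroxy-3,5-dimethoxyphenoxy)-3,5-dimethoxybenzoate | COC(=O)c1cc(OC)c(Oc2cc(OC)c(O)c(OC)c2)c(OC)c1 | intermediate
5 | second dienone acid, 1-{4-[2,6-dimethoxy-4-(methoxycarbonyl)phenoxy]-2,6-dimethoxyphenoxy}-3,5-dimethoxy-4-oxocyclohexa-2,5-diene-1-carboxylic acid | COC(=O)c1cc(OC)c(Oc2cc(OC)c(OC3(C(=O)O)C=C(OC)C(=O)C(OC)=C3)c(OC)c2)c(OC)c1 | intermediate
6 | DEF trimer phenol, methyl 4-[4-(4-hydroxy-3,5-dimethoxyphenoxy)-3,5-dimethoxyphenoxy]-3,5-dimethoxybenzoate | COC(=O)c1cc(OC)c(Oc2cc(OC)c(Oc3cc(OC)c(O)c(OC)c3)c(OC)c2)c(OC)c1 | intermediate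
7 | DEF ester, methyl 4-[3,5-dimethoxy-4-(3,4,5-trimethoxyphenoxy)phenoxy]-3,5-dimethoxybenzoate | COC(=O)c1cc(OC)c(Oc2cc(OC)c(Oc3cc(OC)c(OC)c(OC)c3)c(OC)c2)c(OC)c1 | intermediate
8 | DEF benzylic alcohol | OCc1cc(OC)c(Oc2cc(OC)c(Oc3cc(OC)c(OC)c(OC)c3)c(OC)c2)c(OC)c1 | intermediate
9 | DEF aldehyde | O=Cc1cc(OC)c(Oc2cc(OC)c(Oc3cc(OC)c(OC)c(OC)c3)c(OC)c2)c(OC)c1 | intermediate
10 | DEF aryl formate | O=COc1cc(OC)c(Oc2cc(OC)c(Oc3cc(OC)c(OC)c(OC)c3)c(OC)c2)c(OC)c1 | intermediate
11 | DEF phenol | Oc1cc(OC)c(Oc2cc(OC)c(Oc3cc(OC)c(OC)c(OC)c3)c(OC)c2)c(OC)c1 | intermediate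
12 | 4-bromo-2,6-dimethoxyphenol | COc1cc(Br)cc(OC)c1O | starting material
13 | 2-(benzyloxy)-5-bromo-1,3-dimethoxybenzene | COc1cc(Br)cc(OC)c1OCc1ccccc1 | intermediate
14 | 2,4,6-trimethoxyphenol | COc1cc(OC)c(O)c(OC)c1 | starting material
15 | AB benzyl ether | COc1cc(OC)c(Oc2cc(OC)c(OCc3ccccc3)c(OC)c2)c(OC)c1 | intermediate
16 | AB phenol | COc1cc(OC)c(Oc2cc(OC)c(O)c(OC)c2)c(OC)c1 | intermediate
17 | 5-iodo-1,2,3-trimethoxybenzene | Ic1cc(OC)c(OC)c(OC)c1 | starting material
18 | 2-bromo-1-iodo-3,4,5-trimethoxybenzene | Ic1cc(OC)c(OC)c(OC)c1Br | intermediate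
19 | ABC bromide | COc1cc(OC)c(Oc2cc(OC)c(Oc3cc(OC)c(OC)c(OC)c3Br)c(OC)c2)c(OC)c1 | intermediate
20 | ABC aryllithium | COc1cc(OC)c(Oc2cc(OC)c(Oc3cc(OC)c(OC)c(OC)c3[Li])c(OC)c2)c(OC)c1 | intermediate
21 | ABC iodide | COc1cc(OC)c(Oc2cc(OC)c(Oc3cc(OC)c(OC)c(OC)c3I)c(OC)c2)c(OC)c1 | intermediate
22 | pentadeca-O-methyl ether of the target | COc1cc(OC)c(Oc2cc(OC)c(Oc3cc(OC)c(OC)c(OC)c3Oc3cc(OC)c(Oc4cc(OC)c(Oc5cc(OC)c(OC)c(OC)c5)c(OC)c4)c(OC)c3)c(OC)c2)c(OC)c1 | intermediate
23 | CNP0270681.0 | Oc1cc(O)c(Oc2cc(O)c(Oc3cc(O)c(O)c(O)c3Oc3cc(O)c(Oc4cc(O)c(Oc5cc(O)c(O)c(O)c5)c(O)c4)c(O)c3)c(O)c2)c(O)c1 | target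

**Step count**
Total steps: 13. Longest linear sequence: 7 steps (1, 2, 3, 4, 5, 12, 13). The ABC branch (6, 7, 8, 10, 11, 12, 13) is equally long.

**Steps most likely to fail**

Step 1.
- Risk: chain-length control may be lost, because the growing phenol is oxidised more readily than the cap and terminal units can be exchanged through quinone ketals. Self-initiation by the acid monomer, para-para C-C coupling and over-oxidation to quinone may also drain material.
- Fallback (known chemistry, sets out from 1 and returns at 7):
  - 1 is coupled with bromide 13 under the Ullmann conditions of step 7 to give methyl 4-[4-(benzyloxy)-3,5-dimethoxyphenoxy]-3,5-dimethoxybenzoate F1.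
  - Hydrogenolysis (H2, Pd/C) frees dimer phenol 4, which is now isolated.
  - A second Ullmann coupling of 4 with iodide 17 gives 7 directly.
  - Each ether bond is thus made singly, and steps 1 and 2 are replaced by three steps.

Step 12.
- Risk: activation of a C-I bond flanked by two oxygen substituents may be so slow that hydrodeiodination and oxidative loss of the phenoxide outrun C-O bond formation.
- Fallback (sets out from 19 and 11 and returns at 22): the polarity of the bond is inverted, so that the crowded ring C supplies the oxygen and the open C1 of ring D the electrophilic carbon.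
  - 19 is lithiated to 20 as in step 11 and quenched with B(OMe)3 to give the ABC dimethyl boronate F2.
  - Oxidation in the same flask (H2O2, NaOH) gives the ABC phenol F3.
  - 11 is treated with Tf2O and pyridine to give the DEF triflate F4.
  - Palladium-catalysed C-O coupling of F3 with F4 (Pd(OAc)2, t-BuXPhos, K3PO4, toluene, 100 °C) gives 22.

Step 13.
- Risk: cleavage of the fifteen methyl ethers may stall when boron chelates of partly cleaved pyrogallol units precipitate, and the free polyphenol may autoxidise during isolation.
- Fallback (sets out from 22 and returns at 23): the product is derivatised, purified and then released.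
  - After the BBr3 cleavage the crude material is not isolated but acetylated (Ac2O, pyridine, DMAP) to the pentadecaacetate F5.
  - F5 should tolerate air and silica and can be separated from incompletely cleaved material.
  - Acid-catalysed methanolysis (HCl in degassed MeOH, made from AcCl) then frees 23 without any phenoxide stage.

**Further compounds**
F1 | step 1 | methyl 4-[4-(benzyloxy)-3,5-dimethoxyphenoxy]-3,5-dimethoxybenzoate | COC(=O)c1cc(OC)c(Oc2cc(OC)c(OCc3ccccc3)c(OC)c2)c(OC)c1
F2 | step 12 | ABC dimethyl boronate | COc1cc(OC)c(Oc2cc(OC)c(Oc3cc(OC)c(OC)c(OC)c3B(OC)OC)c(OC)c2)c(OC)c1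
F3 | step 12 | ABC phenol, 2-[2,6-dimethoxy-4-(2,4,6-trimethoxyphenoxy)phenoxy]-4,5,6-trimethoxyphenol | COc1cc(OC)c(Oc2cc(OC)c(Oc3cc(OC)c(OC)c(OC)c3O)c(OC)c2)c(OC)c1
F4 | step 12 | DEF triflate | FC(F)(F)S(=O)(=O)Oc1cc(OC)c(Oc2cc(OC)c(Oc3cc(OC)c(OC)c(OC)c3)c(OC)c2)c(OC)c1
F5 | step 13 | pentadecaacetate of the target | CC(=O)Oc1cc(OC(C)=O)c(Oc2cc(OC(C)=O)c(Oc3cc(OC(C)=O)c(OC(C)=O)c(OC(C)=O)c3Oc3cc(OC(C)=O)c(Oc4cc(OC(C)=O)c(Oc5cc(OC(C)=O)c(OC(C)=O)c(OC(C)=O)c5)c(OC(C)=O)c4)c(OC(C)=O)c3)c(OC(C)=O)c2)c(OC(C)=O)c1
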